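A first-order constant cannot fall while it is being measured, so test the step to G for exactly that before running anything forward.

| setting | birch | ash | dawn | summer | autumn |
|---|---|---|---|---|---|
| L | 0.15 M | 0.15 M | 0.15 M | 0.15 M | 0.15 M |
| Z | 2 equiv (fed, over 2.0 min) | 4.5 equiv (fed, over 2.0 min) | 3.00 equiv (fed, over 2.0 min) | 3.00 equiv (fed, over 2.0 min) | 3.00 equiv (fed, over 2.0 min) |
| remark | run made earlier | run made earlier |  |  |  |
| time |  |  | 2.0 min | 6.0 min | 20 min |

Dawn, summer and autumn share one recipe and differ in time, so the three new flasks are one flask stopped at 2.0 min, 6.0 min and 20 min; birch and ash differ from each other in Z.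

| run | time / min | E / % | X / % | L / % | D / % | G / % |
|---|---|---|---|---|---|---|
| birch | 0.200 | 0.8 | 1.2 | 97.5 | 0 | 0 |
| birch | 0.667 | 8.2 | 5.2 | 81.4 | 0 | 0 |
| birch | 1.00 | 17.3 | 6.1 | 67.8 | 0 | 1.6 |
| birch | 1.50 | 35.3 | 7.8 | 46.8 | 0.1 | 4.3 |
| birch | 2.50 | 61.9 | 3.1 | 18.6 | 0 | 12.8 |
| ash | 0.200 | 0.8 | 2.4 | 93.5 | 0 | 0 |
| ash | 0.333 | 3.3 | 4.3 | 86.3 | 0 | 0 |
| ash | 0.667 | 17.0 | 9.1 | 63.6 | 0 | 0.6 |
| ash | 1.33 | 52.1 | 8.6 | 25.1 | 0.8 | 6.0 |
| ash | 2.50 | 75.8 | 2.4 | 2.0 | 0 | 18.7 |

(each reading ± 0.5 percentage points)

- the earlier runs were read with a standard deviation of 0.5 percentage points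

G appears after E, so take the specific rate of G: its gain per minute divided by the mean share of E over an interval. In ash this is 0.236 /min at a mean G/E of 0.0955, but 0.170 /min at 0.193. Birch falls too, from 0.205 /min at 0.112 to 0.175 /min at 0.176. So read G as returning to E, and follow each pair in a straight line down to zero. Ash reads 0.444 and birch 0.542, both rough readings, since a scatter of 0.5 points sits on short differences. Call their mean, 0.493, the ceiling ratio: the G/E at which G stops gaining on E, the equilibrium ratio of thermodynamic control.

- which of these there is most of at the end, counted by the L in it, dawn (E / L / X / G / D)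
- which of these there is most of at the end, counted by the L in it, summer (E / L / X / G / D)
- which of these there is most of at the end, counted by the L in it, autumn (E / L / X / G / D)
- the largest of these amounts at the end, in percent of the L charged, dawn
- the largest of these amounts at the end, in percent of the L charged, summer
- the largest of these amounts at the end, in percent of the L charged, autumn

My reckoning: once L has passed through, E takes 67.0% of the charge and G 33.0%, so E stays above G in summer and autumn. For dawn the ceiling says nothing, as L is still being used.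

The forecast, holding that “G grows in series from E”, gives E at 59% for dawn, G at 52% for summer and G at 96% for autumn, so it parts from my reckoning on summer and autumn.

    Q → J (k = 5.40 × 10⁻⁴ /s)
    L + Z → X (k = 0.0850 /M/s)
    X → E (k = 0.0950 /s)
    E ⇌ G (K = 0.440, k = 0.00440 /s)
    Z + Q ⇌ D (K = 0.520 /M, k = 0.00100 /M/s)
    L + Z ⇌ Q (K = 0.950 /M, k = 0.200 /M/s)
    Q → X (k = 0.0140 /s)

In dawn the feed of Z and the steps from L to E ran to 2.0 min, leaving L 15.5% beside E 62.6% and G 10.5%, and in summer L fell to 0.0662% by 6.0 min while E stood at 73.2% at 3.00 min and then at 69.9%, with G 29.4%. After that E and G exchanged both ways: autumn holds E 69.1%, beside the reckoned 67.0%, and the neighbour of summer with 0.750 equiv of Z, L 34% remaining, reached G/E 0.380, under the ceiling 0.493.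

(Readings and results are calculated from invented constants, and the scatter is random.)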